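**Strategy.** The ten-membered carbocycle (C1–C10, germacrane numbering) is closed last, across C1–C10. The key step exploits the C10(=C14H2)–C1H(OH) 2-methylene carbinol of that ring as the retron of an alkenylchromium–aldehyde addition. An intramolecular Ni/Cr (Nozaki–Hiyama–Kishi) coupling of seco-aldehyde 16 should form the ring, set C1 and release the unprotected target in one operation. In 16 the trans-fused α-methylene lactone, the cis-4,5-epoxide and the C6 angelate are already in place; a 2-bromoallyl arm on C8 and a C1 aldehyde are the reacting ends. 16 arises from an allyl-transposing Cr(II) coupling of a bromomethyl butenolide with a nerol-derived epoxy aldehyde, which sets C6 and C7.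

Key step: step 9

Remark: locants follow germacrane numbering of the target, chosen for convenience (C8 lactone O–CH, C7 ring fusion, C6 CH–O-angeloyl, C5/C4 epoxide with the methyl on C4, C1 carbinol, C10=C14 and C11=C13 exocyclic alkenes, C12 lactone carbonyl).

Step 1
Reactants: 1 nerol
Product: 2 (2S,3R)-2,3-epoxynerol
Conditions: Ti(OiPr)4 (5 mol%), L-(+)-DET (7.5 mol%), TBHP, 4 Å MS, CH2Cl2, −20 °C
Reagents that add atoms: tert-butyl hydroperoxide, CC(C)(C)OO
Why: Sharpless asymmetric epoxidation: the Ti–tartrate complex binds the allylic OH, so only the 2,3-alkene reacts, and L-(+)-DET should deliver oxygen to the face that gives the (2S,3R)-epoxide, fixing C4 (R) and C5 (S) with the ring carbons cis as dictated by the Z alkene.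

Step 2
Reactants: 2 (2S,3R)-2,3-epoxynerol
Product: 3 (2R,3R)-3-methyl-3-(4-methylpent-3-en-1-yl)oxirane-2-carbaldehyde
Conditions: TEMPO (cat.), PhI(OAc)2, CH2Cl2, rt
Reagents that add atoms: none
Why: TEMPO/PhI(OAc)2 (oxoammonium) oxidation of a primary alcohol stops at the aldehyde under near-neutral conditions, so the trisubstituted epoxide, its two stereocenters (the α-carbon is an epoxide carbon and does not enolise readily) and the remote alkene should survive.

Step 3
Reactants: 4 acrolein, 5 2,3-dibromopropene
Product: 7 (3S)-5-bromohexa-1,5-dien-3-ol, via trimethylsilyl ether 6 (not isolated)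
Conditions: CrBr3 (10 mol%), chiral oxazoline–sulfonamide ligand (11 mol%, antipode directing Si-face attack), Et3N (20 mol%), Co phthalocyanine (1 mol%), Mn, TMSCl, 2,6-lutidine, THF, 0 °C → rt; then 1 M HCl, THF, 0 °C
Reagents that add atoms: none
Why: Catalytic asymmetric Nozaki–Hiyama 2-haloallylation: low-valent Cr (Co-assisted) inserts only into the allylic C–Br bond of 5, and the ligand-bound 2-bromoallylchromium(III) should add 1,2 to the Si face of acrolein through a closed transition state to set C8 as S, while Mn/TMSCl turn the chromium over and silyl ether 6 is cleaved on work-up.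

Step 4
Reactants: 7 (3S)-5-bromohexa-1,5-dien-3-ol, 8 2-(bromomethyl)acrylic acid
Product: 9 (3S)-5-bromohexa-1,5-dien-3-yl 2-(bromomethyl)prop-2-enoate
Conditions: DCC, DMAP (5 mol%), CH2Cl2, 0 °C
Reagents that add atoms: none
Why: Steglich esterification acylates the secondary allylic alcohol with retention at C8, and low temperature with only catalytic DMAP should leave the allylic bromide of the acid unsubstituted.

Step 5
Reactants: 9 (3S)-5-bromohexa-1,5-dien-3-yl 2-(bromomethyl)prop-2-enoate
Product: 10 (5S)-3-(bromomethyl)-5-(2-bromoprop-2-en-1-yl)furan-2(5H)-one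
Conditions: Grubbs second-generation catalyst (5 mol%), CH2Cl2 (0.01 M), 40 °C
Reagents that add atoms: none
Why: Ring-closing metathesis: the Ru carbene loads at the monosubstituted vinyl group and closes onto the 1,1-disubstituted acrylate to give the five-membered butenolide with loss of ethene, the electron-poor 2-bromoalkene and the allylic bromide being spectators and C8 untouched.

Step 6
Reactants: 10 (5S)-3-(bromomethyl)-5-(2-bromoprop-2-en-1-yl)furan-2(5H)-one, 3 (2R,3R)-3-methyl-3-(4-methylpent-3-en-1-yl)oxirane-2-carbaldehyde
Product: 11 (4S,5S)-5-(2-bromoprop-2-en-1-yl)-4-{(S)-hydroxy[(2S,3R)-3-methyl-3-(4-methylpent-3-en-1-yl)oxiran-2-yl]methyl}-3-methylideneoxolan-2-one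
Conditions: CrCl2 (3 equiv, Ni-free), THF, 0 °C → rt; pH 7 buffer work-up
Reagents that add atoms: none
Why: Nozaki–Hiyama (Barbier-type) allylation with allylic transposition: Ni-free Cr(II) reduces only the allylic bromide, and the allylchromium(III) should add through C7 in a chair Zimmerman–Traxler transition state on the butenolide face anti to the C9 arm (7,8-trans), the ring-locked E-type allyl geometry giving the 6,7-anti relationship and Felkin–Anh attack anti to the epoxide C5–O bond giving 6S, three mutually reinforcing preferences, while the alkene moves to the exocyclic C11=C13 position.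

Step 7
Reactants: 11 the C6 carbinol from step 6, 12 angelic acid
Product: 14 (S)-[(2S,3R)-2-(2-bromoprop-2-en-1-yl)-4-methylidene-5-oxooxolan-3-yl][(2S,3R)-3-methyl-3-(4-methylpent-3-en-1-yl)oxiran-2-yl]methyl (2Z)-2-methylbut-2-enoate, via mixed anhydride 13 (not isolated)
Conditions: 12, 2,4,6-trichlorobenzoyl chloride, Et3N, toluene, rt; then 11, 80 °C
Reagents that add atoms: none
Why: Yamaguchi mixed-anhydride esterification without DMAP acylates the hindered C6 hydroxyl with retention, and the absence of a nucleophilic catalyst should prevent isomerisation of the angelate to the tiglate and conjugate addition to the α-methylene lactone.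

Step 8
Reactants: 14 the C6 angelate from step 7
Product: 16 (S)-[(2S,3R)-2-(2-bromoprop-2-en-1-yl)-4-methylidene-5-oxooxolan-3-yl][(2S,3R)-3-methyl-3-(3-oxopropyl)oxiran-2-yl]methyl (2Z)-2-methylbut-2-enoate, via secondary ozonide 15 (not isolated)
Conditions: O3, CH2Cl2, −78 °C, Sudan Red 7B end point; Me2S, −78 °C → rt
Reagents that add atoms: ozone, [O-][O+]=O
Why: Chemoselective ozonolysis (Criegee mechanism): electrophilic ozone should attack the electron-rich trisubstituted alkene far faster than the three deactivated alkenes (α-methylene lactone, angelate, 2-bromoalkene), and Me2S reduces ozonide 15 to the C1 aldehyde and acetone without touching the epoxide or any stereocenter.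

Step 9
Reactants: 16 the seco-aldehyde from step 8
Product: 17 (1S,4R,5S,6S,7R,8S)-6-angeloyloxy-4,5-epoxy-1-hydroxygermacra-10(14),11(13)-dien-12,8-olide (CNP0104965.1)
Conditions: CrCl2 (6 equiv), chiral oxazoline–sulfonamide ligand (6.6 equiv, antipode directing Re-face attack), Et3N, NiCl2 (cat.), THF, rt, slow addition of 16 (final 2 mM)
Reagents that add atoms: none
Why: Ni(0), formed from NiCl2 by Cr(II), inserts into the C10–Br bond, the alkenyl group passes to Cr(III), and the alkenylchromium adds 1,2 to the C1 aldehyde, so that work-up should give the free C1 carbinol and hence the target with no protecting-group step. The closest known reaction type is the intramolecular Nozaki–Hiyama–Kishi alkenyl halide–aldehyde cyclisation to medium and large carbocycles, run here with a stoichiometric chiral Cr(III)–sulfonamide complex. The ten-membered carbocycle closes in a 10-exo-trig mode at the aldehyde carbon through the new C1–C10 bond, the lactone and epoxide rings being spectators. The new stereocenter C1 (S) is set by Re-face addition under control of the chiral ligand on chromium, acting on a chain already folded by the trans-lactone and the cis-epoxide. The step needs chemoselectivity and cyclisation over oligomerisation: only the C(sp2)–Br bond reacts with Ni(0), alkenylchromium(III) adds to the aldehyde but not to the lactone, angelate, epoxide or enoate, no β-leaving group is present (the lactone oxygen sits γ), and high dilution with the two built-in turn elements favours ring closure.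

**Compound list**
1 | nerol, (2Z)-3,7-dimethylocta-2,6-dien-1-ol | CC(C)=CCC/C(C)=C\CO | starting material
2 | (2S,3R)-2,3-epoxynerol, [(2S,3R)-3-methyl-3-(4-methylpent-3-en-1-yl)oxiran-2-yl]methanol | CC(C)=CCC[C@@]1(C)O[C@H]1CO | intermediate
3 | (2R,3R)-3-methyl-3-(4-methylpent-3-en-1-yl)oxirane-2-carbaldehyde | CC(C)=CCC[C@@]1(C)O[C@H]1C=O | intermediate
4 | acrolein | C=CC=O | starting material
5 | 2,3-dibromopropene | C=C(Br)CBr | starting material
6 | [(3S)-5-bromohexa-1,5-dien-3-yl]oxy(trimethyl)silane | C=C[C@@H](O[Si](C)(C)C)CC(Br)=C | intermediate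
7 | (3S)-5-bromohexa-1,5-dien-3-ol | C=C[C@@H](O)CC(Br)=C | intermediate
8 | 2-(bromomethyl)acrylic acid | C=C(CBr)C(=O)O | starting material
9 | (3S)-5-bromohexa-1,5-dien-3-yl 2-(bromomethyl)prop-2-enoate | C=C[C@@H](OC(=O)C(=C)CBr)CC(Br)=C | intermediate
10 | (5S)-3-(bromomethyl)-5-(2-bromoprop-2-en-1-yl)furan-2(5H)-one | BrCC1=C[C@H](CC(Br)=C)OC1=O | intermediate
11 | (4S,5S)-5-(2-bromoprop-2-en-1-yl)-4-{(S)-hydroxy[(2S,3R)-3-methyl-3-(4-methylpent-3-en-1-yl)oxiran-2-yl]methyl}-3-methylideneoxolan-2-one | C=C1C(=O)O[C@@H](CC(Br)=C)[C@@H]1[C@H](O)[C@@H]1O[C@]1(C)CCC=C(C)C | intermediate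
12 | angelic acid, (2Z)-2-methylbut-2-enoic acid | C/C=C(/C)C(=O)O | starting material
13 | (2Z)-2-methylbut-2-enoic 2,4,6-trichlorobenzoic anhydride | C/C=C(/C)C(=O)OC(=O)c1c(Cl)cc(Cl)cc1Cl | intermediate
14 | (S)-[(2S,3R)-2-(2-bromoprop-2-en-1-yl)-4-methylidene-5-oxooxolan-3-yl][(2S,3R)-3-methyl-3-(4-methylpent-3-en-1-yl)oxiran-2-yl]methyl (2Z)-2-methylbut-2-enoate | C=C1C(=O)O[C@@H](CC(Br)=C)[C@@H]1[C@H](OC(=O)/C(C)=C\C)[C@@H]1O[C@]1(C)CCC=C(C)C | intermediate
15 | secondary ozonide of 14: the same ester with a 2-(5,5-dimethyl-1,2,4-trioxolan-3-yl)ethyl group on the oxirane (both epimers at the trioxolane carbon) | C=C1C(=O)O[C@@H](CC(Br)=C)[C@@H]1[C@H](OC(=O)/C(C)=C\C)[C@@H]1O[C@]1(C)CCC1OOC(C)(C)O1 | intermediate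
16 | (S)-[(2S,3R)-2-(2-bromoprop-2-en-1-yl)-4-methylidene-5-oxooxolan-3-yl][(2S,3R)-3-methyl-3-(3-oxopropyl)oxiran-2-yl]methyl (2Z)-2-methylbut-2-enoate | C=C1C(=O)O[C@@H](CC(Br)=C)[C@@H]1[C@H](OC(=O)/C(C)=C\C)[C@@H]1O[C@]1(C)CCC=O | intermediate
17 | (1S,4R,5S,6S,7R,8S)-6-angeloyloxy-4,5-epoxy-1-hydroxygermacra-10(14),11(13)-dien-12,8-olide (CNP0104965.1) | C=C1C(=O)O[C@H]2CC(=C)[C@@H](O)CC[C@@]3(C)O[C@H]3[C@@H](OC(=O)/C(C)=C\C)[C@H]12 | target

**Step count.** Total: 9 steps. Longest linear sequence: 7 steps (steps 3–9, from acrolein and 2,3-dibromopropene).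

**Steps most likely to fail**

1. Step 9. The ring closure may proceed with insufficient facial discrimination at the C1 aldehyde, the ligand bias being opposed by the conformational bias of the forming ten-membered ring. The fallback sets out from 16 and comes back at 17. The ring is closed under ligand-free CrCl2/NiCl2 (DMSO, high dilution) without regard to C1. The resulting (1R)-epimer of 17 F1, alone or mixed with 17, is oxidised at the allylic carbinol with Dess–Martin periodinane to the cross-conjugated C1 ketone F2. F2 is reduced with (R)-Me-CBS/catecholborane, the C10 alkenyl group acting as the large substituent, which should give the 1S alcohol 17 under reagent control.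

2. Step 8. Ozone may over-oxidise, cleaving the 2-bromoalkene, the angelate or the α-methylene lactone before the prenyl alkene is consumed. The fallback sets out from 14 and comes back at 16. Dihydroxylation with OsO4 (cat.)/NMO, selective for the electron-rich trisubstituted alkene, should give the vicinal diol of 14 F3 (both epimers at the secondary carbinol serve). NaIO4 in aqueous THF then cleaves it to 16 under neutral conditions.

3. Step 6. Facial selectivity at the epoxy aldehyde may erode if Cr(III) chelates the aldehyde and epoxide oxygens and this competes with the Felkin pathway, giving the C6 epimer. The fallback sets out from 10 and 3 and comes back at 14, bypassing step 7. The coupling is accepted as it falls, and the (6R)-epimer of 11 F4 is esterified with angelic acid 12 under Mitsunobu conditions (PPh3, DIAD, toluene, 0 °C). This installs the angelate with inversion at C6 and should give 14 directly.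

**Further compounds**
F1 | step 9 | (1R)-epimer of 17 | C=C1C(=O)O[C@H]2CC(=C)[C@H](O)CC[C@@]3(C)O[C@H]3[C@@H](OC(=O)/C(C)=C\C)[C@H]12
F2 | step 9 | C1 ketone of the closed ring system (1-oxo analogue of 17) | C=C1C(=O)O[C@H]2CC(=C)C(=O)CC[C@@]3(C)O[C@H]3[C@@H](OC(=O)/C(C)=C\C)[C@H]12
F3 | step 8 | vicinal diol of 14 (3,4-dihydroxy-4-methylpentyl chain on the oxirane) | C=C1C(=O)O[C@@H](CC(Br)=C)[C@@H]1[C@H](OC(=O)/C(C)=C\C)[C@@H]1O[C@]1(C)CCC(O)C(C)(C)O
F4 | step 6 | (6R)-epimer of 11 | C=C1C(=O)O[C@@H](CC(Br)=C)[C@@H]1[C@@H](O)[C@@H]1O[C@]1(C)CCC=C(C)C
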